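The 1,2-dioxolane is disconnected by taking O1–O2 out from between its two quaternary carbons: C3 and C5, 1,3-related across C4, become the C3–C5 bond of a cyclopropane that already carries both methyl groups and the complete (R)-methyl-branched chain. In the key step a cyclopropyl oxirane takes up H2O2 under Lewis acid catalysis, so that the carbocycle C3–C4–C5 is expanded by two oxygen atoms to the five-membered peroxide; C5 is formed with inversion from a cyclopropane stereocentre set by asymmetric Simmons–Smith cyclopropanation, and the oxirane carbons emerge as a vinyl group on C3, the later acetic acid. The phenyldiene is attached last by Horner–Wadsworth–Emmons olefination.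

Key step: step 10

Remark: oxirane 16 is carried as a mixture of epimers at the oxirane carbon and the alkene geometry of 17 is immaterial, because both positions merge into one allyl cation in step 10; C3 of the dioxolane is not expected to form with a strong facial bias, so its control rests on separation and re-equilibration as described in step 10.

Step 1
Reactants: 1 6-bromohexan-1-ol
Product: 2 [(6-bromohexyl)oxy](tert-butyl)diphenylsilane
Conditions: TBDPSCl, imidazole, DMF, rt
Reagents that add atoms: tert-butyl(chloro)diphenylsilane, CC(C)(C)[Si](Cl)(c1ccccc1)c1ccccc1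
Why: Imidazole-promoted silylation protects the primary alcohol as an acid-tolerant silyl ether and leaves the bromide untouched.

Step 2
Reactants: 2 [(6-bromohexyl)oxy](tert-butyl)diphenylsilane; 3 (S)-3-bromo-2-methylpropan-1-ol
Product: 6 (R)-9-[(tert-butyldiphenylsilyl)oxy]-2-methylnonan-1-ol, via silyloxyhexylmagnesium bromide 4 (not isolated), via chloromagnesium bromoalkoxide 5 (not isolated)
Conditions: 2, Mg, THF, 40 °C; 3, MeMgCl, THF, −20 °C; combine, Li2CuCl4 (3 mol%), −20 → 0 °C; aq. NH4Cl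
Reagents that add atoms: none
Why: Copper-catalysed sp3–sp3 cross-coupling of a primary Grignard reagent with a primary bromide; the stereocentre of 3 is not a reacting centre and is carried over (its descriptor becomes R only because CH2Br is replaced by an alkyl chain).

Step 3
Reactants: 6 (R)-9-[(tert-butyldiphenylsilyl)oxy]-2-methylnonan-1-ol
Product: 7 {[(R)-9-bromo-8-methylnonyl]oxy}(tert-butyl)diphenylsilane
Conditions: CBr4, PPh3, CH2Cl2, 0 °C
Reagents that add atoms: tetrabromomethane, BrC(Br)(Br)Br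
Why: Appel bromination of the primary alcohol under neutral conditions that spare the silyl ether and the adjacent stereocentre.

Step 4
Reactants: 8 ethyl 2-methyl-3-oxobutanoate
Product: 10 ethyl (Z)-2-methyl-3-{[(trifluoromethyl)sulfonyl]oxy}but-2-enoate, via sodium enolate 9 (not isolated)
Conditions: NaH, Et2O, 0 °C; Tf2O, 0 °C
Reagents that add atoms: trifluoromethanesulfonic anhydride, O=S(=O)(OS(=O)(=O)C(F)(F)F)C(F)(F)F
Why: O-triflation of the chelated sodium enolate of the β-keto ester, in which enolate oxygen and ester are held cis, should give the (Z)-enol triflate.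

Step 5
Reactants: 7 {[(R)-9-bromo-8-methylnonyl]oxy}(tert-butyl)diphenylsilane; 10 ethyl (Z)-2-methyl-3-{[(trifluoromethyl)sulfonyl]oxy}but-2-enoate
Product: 12 ethyl (2Z,5R)-12-[(tert-butyldiphenylsilyl)oxy]-2,3,5-trimethyldodec-2-enoate, via alkylmagnesium bromide 11 (not isolated)
Conditions: 7, Mg, THF, 40 °C; then 10, Fe(acac)3 (5 mol%), THF/NMP, −30 °C
Reagents that add atoms: none
Why: Iron-catalysed cross-coupling of an alkyl Grignard reagent with an alkenyl triflate proceeds with retention of the alkene geometry and tolerates the ester at low temperature, giving the tetrasubstituted (Z)-enoate.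

Step 6
Reactants: 12 ethyl (2Z,5R)-12-[(tert-butyldiphenylsilyl)oxy]-2,3,5-trimethyldodec-2-enoate
Product: 13 (2Z,5R)-12-[(tert-butyldiphenylsilyl)oxy]-2,3,5-trimethyldodec-2-en-1-ol
Conditions: DIBAL-H (2.5 equiv), CH2Cl2, −78 → 0 °C; Rochelle salt
Reagents that add atoms: none
Why: DIBAL-H 1,2-reduction of the enoate gives the allylic alcohol without touching the alkene geometry.

Step 7
Reactants: 13 (2Z,5R)-12-[(tert-butyldiphenylsilyl)oxy]-2,3,5-trimethyldodec-2-en-1-ol
Product: 14 [(1R,2S)-2-{(R)-9-[(tert-butyldiphenylsilyl)oxy]-2-methylnonyl}-1,2-dimethylcyclopropyl]methanol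
Conditions: Et2Zn, CH2I2, DME, CH2Cl2, −10 °C; (4S,5S)-2-butyl-N,N,N′,N′-tetramethyl-1,3,2-dioxaborolane-4,5-dicarboxamide (1.2 equiv); −10 °C → rt
Reagents that add atoms: diiodomethane, ICI
Why: Dioxaborolane-mediated asymmetric Simmons–Smith cyclopropanation of the allylic zinc alkoxide: the (4S,5S)-ligand, mirror image of the one known to give the (1S) carbinol carbon, should deliver CH2 to the face that makes C1 (R), and stereospecific syn addition to the (Z)-alkene then fixes C2 as (S).

Step 8
Reactants: 14 [(1R,2S)-2-{(R)-9-[(tert-butyldiphenylsilyl)oxy]-2-methylnonyl}-1,2-dimethylcyclopropyl]methanol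
Product: 15 (1R,2S)-2-{(R)-9-[(tert-butyldiphenylsilyl)oxy]-2-methylnonyl}-1,2-dimethylcyclopropane-1-carbaldehyde
Conditions: Dess–Martin periodinane, CH2Cl2, 0 °C → rt
Reagents that add atoms: none
Why: Dess–Martin oxidation of the primary alcohol gives an aldehyde whose α-carbon is quaternary and therefore cannot epimerise.

Step 9
Reactants: 15 (1R,2S)-2-{(R)-9-[(tert-butyldiphenylsilyl)oxy]-2-methylnonyl}-1,2-dimethylcyclopropane-1-carbaldehyde
Product: 16 2-[(1R,2S)-2-{(R)-9-[(tert-butyldiphenylsilyl)oxy]-2-methylnonyl}-1,2-dimethylcyclopropyl]oxirane (both epimers at the oxirane carbon)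
Conditions: Me3S+ I−, n-BuLi, THF, −10 °C → rt
Reagents that add atoms: trimethylsulfonium iodide, C[S+](C)C.[I-]
Why: Corey–Chaykovsky methylene transfer from dimethylsulfonium methylide to the hindered aldehyde gives the terminal oxirane; the new centre need not be controlled.

Step 10
Reactants: 16 2-[(1R,2S)-2-{(R)-9-[(tert-butyldiphenylsilyl)oxy]-2-methylnonyl}-1,2-dimethylcyclopropyl]oxirane
Product: 18 (3R,5R)-5-{(R)-9-[(tert-butyldiphenylsilyl)oxy]-2-methylnonyl}-3-ethenyl-3,5-dimethyl-1,2-dioxolane, via allylic alcohol hydroperoxide 17 (not isolated)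
Conditions: anhydrous H2O2 in Et2O (10 equiv), TMSOTf (0.2 equiv), Et2O, −78 → 0 °C; Et3N quench
Reagents that add atoms: hydrogen peroxide, OO
Why: Proposed new method: Lewis-acid activation opens the oxirane at the cyclopropyl-substituted carbon to a cyclopropylcarbinyl (bicyclobutonium) cation whose charge is relayed to the quaternary ring carbon C5; H2O2 attacks C5 opposite to the breaking C3–C5 bond to give hydroperoxide 17, and the same acid then ionises the allylic alcohol of 17 to an allyl cation with a tertiary terminus at C3 that the hydroperoxide captures in a 5-exo-trig closure, so that O–O is formally inserted into the C3–C5 bond of the cyclopropane. The closest known reaction types are the stereoinvertive nucleophilic substitution at quaternary carbons of cyclopropylcarbinols (homoallylic products with halide, carboxylate or hydroxyl nucleophiles) and the Lewis-acid perhydrolysis of oxetanes and epoxides at tertiary carbon with inversion. C5 is controlled by the (2S) cyclopropane centre from step 7, which backside attack translates into (5R). C3 is formed in a reversible ionisation–capture step without a strong intrinsic facial bias, so the (3R) isomer is separated by chromatography and material epimeric at C3 is returned to the reaction conditions, where it should re-equilibrate through the same allyl cation. The step needs attack at the tertiary ring carbon instead of the carbinyl carbon or the ring CH2, which the tertiary substitution at C5 and the reversibility of capture at the secondary carbinyl position should secure, and 5-exo closure at the tertiary allyl terminus instead of 7-endo closure at the primary one.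

Step 11
Reactants: 18 (3R,5R)-5-{(R)-9-[(tert-butyldiphenylsilyl)oxy]-2-methylnonyl}-3-ethenyl-3,5-dimethyl-1,2-dioxolane
Product: 20 2-[(3S,5R)-5-{(R)-9-[(tert-butyldiphenylsilyl)oxy]-2-methylnonyl}-3,5-dimethyl-1,2-dioxolan-3-yl]ethan-1-ol, via B-alkyl-9-BBN 19 (not isolated)
Conditions: 9-BBN, THF, 0 °C → rt; NaBO3·4H2O, THF/H2O, rt
Reagents that add atoms: sodium perborate, [Na+].[Na+].O[B-]1(O)OO[B-](O)(O)OO1
Why: Anti-Markovnikov hydroboration–oxidation of the terminal vinyl group with a dialkylborane that should leave the hindered dialkyl peroxide alone; C3 is untouched (its descriptor changes to S only by CIP ranking).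

Step 12
Reactants: 20 2-[(3S,5R)-5-{(R)-9-[(tert-butyldiphenylsilyl)oxy]-2-methylnonyl}-3,5-dimethyl-1,2-dioxolan-3-yl]ethan-1-ol
Product: 22 2-[(3R,5R)-5-{(R)-9-[(tert-butyldiphenylsilyl)oxy]-2-methylnonyl}-3,5-dimethyl-1,2-dioxolan-3-yl]acetic acid, via aldehyde 21 (not isolated)
Conditions: TEMPO (0.2 equiv), PhI(OAc)2 (2.2 equiv), MeCN/H2O/CH2Cl2, rt
Reagents that add atoms: water, O
Why: Oxoammonium (TEMPO/iodine(III)) oxidation of the primary alcohol through the aldehyde hydrate to the carboxylic acid under near-neutral conditions compatible with the peroxide and the silyl ether.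

Step 13
Reactants: 22 2-[(3R,5R)-5-{(R)-9-[(tert-butyldiphenylsilyl)oxy]-2-methylnonyl}-3,5-dimethyl-1,2-dioxolan-3-yl]acetic acid
Product: 23 2-[(3R,5R)-5-[(R)-9-hydroxy-2-methylnonyl]-3,5-dimethyl-1,2-dioxolan-3-yl]acetic acid
Conditions: HF·pyridine, THF/pyridine, 0 °C → rt
Reagents that add atoms: none
Why: Fluoride-mediated cleavage of the silyl ether under buffered conditions that do not affect the peroxide or the acid.

Step 14
Reactants: 23 2-[(3R,5R)-5-[(R)-9-hydroxy-2-methylnonyl]-3,5-dimethyl-1,2-dioxolan-3-yl]acetic acid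
Product: 24 2-[(3R,5R)-3,5-dimethyl-5-[(R)-2-methyl-9-oxononyl]-1,2-dioxolan-3-yl]acetic acid
Conditions: Dess–Martin periodinane, CH2Cl2, 0 °C → rt
Reagents that add atoms: none
Why: Dess–Martin oxidation stops at the aldehyde and tolerates the free acid and the peroxide.

Step 15
Reactants: 24 2-[(3R,5R)-3,5-dimethyl-5-[(R)-2-methyl-9-oxononyl]-1,2-dioxolan-3-yl]acetic acid; 25 diethyl [(E)-3-phenylprop-2-en-1-yl]phosphonate
Product: 28 2-[(3R,5R)-3,5-dimethyl-5-[(2R,9E,11E)-2-methyl-12-phenyldodeca-9,11-dien-1-yl]-1,2-dioxolan-3-yl]acetic acid, via lithiated phosphonate 26 (not isolated), via lithium carboxylate 27 (not isolated)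
Conditions: 25 (2.5 equiv), LiHMDS (3.4 equiv), THF, −78 °C; add 24, −78 °C → rt; 1 M HCl
Reagents that add atoms: none
Why: Horner–Wadsworth–Emmons olefination with the stabilised allylic phosphonate anion should form the new C9=C10 bond E-selectively while the cinnamyl E bond is retained; the carboxylate is inert and the peroxide carbons bear no α-hydrogen.

Compound list
1 | 6-bromohexan-1-ol | OCCCCCCBr | starting material
2 | [(6-bromohexyl)oxy](tert-butyl)diphenylsilane | BrCCCCCCO[Si](c1ccccc1)(c1ccccc1)C(C)(C)C | intermediate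
3 | (S)-3-bromo-2-methylpropan-1-ol | OC[C@H](C)CBr | starting material
4 | {6-[(tert-butyldiphenylsilyl)oxy]hexyl}magnesium bromide (not isolated) | Br[Mg]CCCCCCO[Si](c1ccccc1)(c1ccccc1)C(C)(C)C | intermediate
5 | chloromagnesium (S)-3-bromo-2-methylpropan-1-olate (not isolated) | Cl[Mg]OC[C@H](C)CBr | intermediate
6 | (R)-9-[(tert-butyldiphenylsilyl)oxy]-2-methylnonan-1-ol | OC[C@H](C)CCCCCCCO[Si](c1ccccc1)(c1ccccc1)C(C)(C)C | intermediate
7 | {[(R)-9-bromo-8-methylnonyl]oxy}(tert-butyl)diphenylsilane | BrC[C@H](C)CCCCCCCO[Si](c1ccccc1)(c1ccccc1)C(C)(C)C | intermediate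
8 | ethyl 2-methyl-3-oxobutanoate | CCOC(=O)C(C)C(C)=O | starting material
9 | sodium (Z)-enolate of ethyl 2-methyl-3-oxobutanoate (not isolated) | [Na+].CCOC(=O)/C(C)=C(C)\[O-] | intermediate
10 | ethyl (Z)-2-methyl-3-{[(trifluoromethyl)sulfonyl]oxy}but-2-enoate | CCOC(=O)/C(C)=C(C)\OS(=O)(=O)C(F)(F)F | intermediate
11 | {(R)-9-[(tert-butyldiphenylsilyl)oxy]-2-methylnonyl}magnesium bromide (not isolated) | Br[Mg]C[C@H](C)CCCCCCCO[Si](c1ccccc1)(c1ccccc1)C(C)(C)C | intermediate
12 | ethyl (2Z,5R)-12-[(tert-butyldiphenylsilyl)oxy]-2,3,5-trimethyldodec-2-enoate | CCOC(=O)/C(C)=C(C)\C[C@H](C)CCCCCCCO[Si](c1ccccc1)(c1ccccc1)C(C)(C)C | intermediate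
13 | (2Z,5R)-12-[(tert-butyldiphenylsilyl)oxy]-2,3,5-trimethyldodec-2-en-1-ol | OC/C(C)=C(C)\C[C@H](C)CCCCCCCO[Si](c1ccccc1)(c1ccccc1)C(C)(C)C | intermediate
14 | [(1R,2S)-2-{(R)-9-[(tert-butyldiphenylsilyl)oxy]-2-methylnonyl}-1,2-dimethylcyclopropyl]methanol | OC[C@]1(C)C[C@]1(C)C[C@H](C)CCCCCCCO[Si](c1ccccc1)(c1ccccc1)C(C)(C)C | intermediate
15 | (1R,2S)-2-{(R)-9-[(tert-butyldiphenylsilyl)oxy]-2-methylnonyl}-1,2-dimethylcyclopropane-1-carbaldehyde | O=C[C@]1(C)C[C@]1(C)C[C@H](C)CCCCCCCO[Si](c1ccccc1)(c1ccccc1)C(C)(C)C | intermediate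
16 | 2-[(1R,2S)-2-{(R)-9-[(tert-butyldiphenylsilyl)oxy]-2-methylnonyl}-1,2-dimethylcyclopropyl]oxirane (both epimers at the oxirane carbon) | C1OC1[C@]1(C)C[C@]1(C)C[C@H](C)CCCCCCCO[Si](c1ccccc1)(c1ccccc1)C(C)(C)C | intermediate
17 | (2E,5R,7R)-14-[(tert-butyldiphenylsilyl)oxy]-5-hydroperoxy-3,5,7-trimethyltetradec-2-en-1-ol (not isolated) | OC/C=C(C)/C[C@](C)(OO)C[C@H](C)CCCCCCCO[Si](c1ccccc1)(c1ccccc1)C(C)(C)C | intermediate
18 | (3R,5R)-5-{(R)-9-[(tert-butyldiphenylsilyl)oxy]-2-methylnonyl}-3-ethenyl-3,5-dimethyl-1,2-dioxolane | C[C@H](CCCCCCCO[Si](c1ccccc1)(c1ccccc1)C(C)(C)C)C[C@]1(C)C[C@](C)(C=C)OO1 | intermediate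
19 | 9-{2-[(3S,5R)-5-{(R)-9-[(tert-butyldiphenylsilyl)oxy]-2-methylnonyl}-3,5-dimethyl-1,2-dioxolan-3-yl]ethyl}-9-borabicyclo[3.3.1]nonane (not isolated) | C[C@H](CCCCCCCO[Si](c1ccccc1)(c1ccccc1)C(C)(C)C)C[C@]1(C)C[C@](C)(CCB2C3CCCC2CCC3)OO1 | intermediate
20 | 2-[(3S,5R)-5-{(R)-9-[(tert-butyldiphenylsilyl)oxy]-2-methylnonyl}-3,5-dimethyl-1,2-dioxolan-3-yl]ethan-1-ol | C[C@H](CCCCCCCO[Si](c1ccccc1)(c1ccccc1)C(C)(C)C)C[C@]1(C)C[C@](C)(CCO)OO1 | intermediate
21 | 2-[(3R,5R)-5-{(R)-9-[(tert-butyldiphenylsilyl)oxy]-2-methylnonyl}-3,5-dimethyl-1,2-dioxolan-3-yl]acetaldehyde (not isolated) | C[C@H](CCCCCCCO[Si](c1ccccc1)(c1ccccc1)C(C)(C)C)C[C@]1(C)C[C@](C)(CC=O)OO1 | intermediate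
22 | 2-[(3R,5R)-5-{(R)-9-[(tert-butyldiphenylsilyl)oxy]-2-methylnonyl}-3,5-dimethyl-1,2-dioxolan-3-yl]acetic acid | C[C@H](CCCCCCCO[Si](c1ccccc1)(c1ccccc1)C(C)(C)C)C[C@]1(C)C[C@](C)(CC(=O)O)OO1 | intermediate
23 | 2-[(3R,5R)-5-[(R)-9-hydroxy-2-methylnonyl]-3,5-dimethyl-1,2-dioxolan-3-yl]acetic acid | C[C@H](CCCCCCCO)C[C@]1(C)C[C@](C)(CC(=O)O)OO1 | intermediate
24 | 2-[(3R,5R)-3,5-dimethyl-5-[(R)-2-methyl-9-oxononyl]-1,2-dioxolan-3-yl]acetic acid | C[C@H](CCCCCCC=O)C[C@]1(C)C[C@](C)(CC(=O)O)OO1 | intermediate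
25 | diethyl [(E)-3-phenylprop-2-en-1-yl]phosphonate | CCOP(=O)(OCC)C/C=C/c1ccccc1 | starting material
26 | lithium salt of the α-carbanion of 25 (not isolated) | [Li+].CCOP(=O)(OCC)[CH-]/C=C/c1ccccc1 | intermediate
27 | lithium 2-[(3R,5R)-3,5-dimethyl-5-[(R)-2-methyl-9-oxononyl]-1,2-dioxolan-3-yl]acetate (not isolated) | [Li+].C[C@H](CCCCCCC=O)C[C@]1(C)C[C@](C)(CC(=O)[O-])OO1 | intermediate
28 | 2-[(3R,5R)-3,5-dimethyl-5-[(2R,9E,11E)-2-methyl-12-phenyldodeca-9,11-dien-1-yl]-1,2-dioxolan-3-yl]acetic acid | C[C@H](CCCCCC/C=C/C=C/c1ccccc1)C[C@]1(C)C[C@](C)(CC(=O)O)OO1 | target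

Total step count: 15. Longest linear sequence: 14 steps (steps 1–3 and 5–15, from 6-bromohexan-1-ol); step 4 is a one-step side branch.

Steps most likely to fail

Step 10 (proposed new method). The cation may be captured at the carbinyl carbon without ring opening, relax to an open tertiary cation so that configuration at C5 erodes, undergo a Meinwald-type hydride shift, or the hydroperoxide may fragment under the acid. The fallback uses known chemistry and sets out from 15. Wittig methylenation (Ph3P=CH2, THF) gives (1S,2S)-2-{(R)-9-[(tert-butyldiphenylsilyl)oxy]-2-methylnonyl}-1-ethenyl-1,2-dimethylcyclopropane F1. Selenyl-radical-catalysed aerobic oxygenation of this vinylcyclopropane (PhSeSePh cat., AIBN, O2, hν, MeCN, 0 °C) then expands the same three-membered ring: the selenyl radical adds to the vinyl group, the cyclopropylcarbinyl radical opens to the tertiary radical at C5, O2 is captured, the peroxyl radical closes 5-exo and the selenyl radical is expelled. The route is rejoined at 18. In this variant neither C5 nor C3 is controlled, so 18 would have to be separated from its ring diastereomers by preparative HPLC.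

Step 7. Methylene transfer to the tetrasubstituted (Z)-alkene may be sluggish and the facial selectivity of the ligand insufficient. The fallback sets out from 13. Hydroxyl-directed cyclopropanation without chiral ligand (Et2Zn, CH2I2, CH2Cl2) gives both ring diastereomers. Esterification with (S)-2-methoxy-2-phenylacetic acid (DCC, DMAP) and chromatographic separation gives [(1R,2S)-2-{(R)-9-[(tert-butyldiphenylsilyl)oxy]-2-methylnonyl}-1,2-dimethylcyclopropyl]methyl (S)-2-methoxy-2-phenylacetate F2. Methanolysis (K2CO3, MeOH) returns the route to 14.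

Step 11. The borane may reduce the O–O bond, or hydroboration of the neopentyl-type vinyl group may be too slow to compete. The fallback sets out from 18 and avoids hydride reagents. Ozonolysis (O3, CH2Cl2, −78 °C; Me2S) gives (3R,5R)-5-{(R)-9-[(tert-butyldiphenylsilyl)oxy]-2-methylnonyl}-3,5-dimethyl-1,2-dioxolane-3-carbaldehyde F3. Wittig homologation (Ph3P=CHOMe, THF) gives (3R,5R)-5-{(R)-9-[(tert-butyldiphenylsilyl)oxy]-2-methylnonyl}-3-(2-methoxyethenyl)-3,5-dimethyl-1,2-dioxolane F4. Mild acid hydrolysis gives aldehyde 21, and Pinnick oxidation (NaClO2, NaH2PO4, 2-methylbut-2-ene) rejoins the route at 22.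

Further compounds
F1 | step 10 | (1S,2S)-2-{(R)-9-[(tert-butyldiphenylsilyl)oxy]-2-methylnonyl}-1-ethenyl-1,2-dimethylcyclopropane | C=C[C@]1(C)C[C@]1(C)C[C@H](C)CCCCCCCO[Si](c1ccccc1)(c1ccccc1)C(C)(C)C
F2 | step 7 | [(1R,2S)-2-{(R)-9-[(tert-butyldiphenylsilyl)oxy]-2-methylnonyl}-1,2-dimethylcyclopropyl]methyl (S)-2-methoxy-2-phenylacetate | CO[C@H](C(=O)OC[C@]1(C)C[C@]1(C)C[C@H](C)CCCCCCCO[Si](c1ccccc1)(c1ccccc1)C(C)(C)C)c1ccccc1
F3 | step 11 | (3R,5R)-5-{(R)-9-[(tert-butyldiphenylsilyl)oxy]-2-methylnonyl}-3,5-dimethyl-1,2-dioxolane-3-carbaldehyde | C[C@H](CCCCCCCO[Si](c1ccccc1)(c1ccccc1)C(C)(C)C)C[C@]1(C)C[C@](C)(C=O)OO1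
F4 | step 11 | (3R,5R)-5-{(R)-9-[(tert-butyldiphenylsilyl)oxy]-2-methylnonyl}-3-(2-methoxyethenyl)-3,5-dimethyl-1,2-dioxolane (E/Z mixture) | C[C@H](CCCCCCCO[Si](c1ccccc1)(c1ccccc1)C(C)(C)C)C[C@]1(C)C[C@](C)(C=COC)OO1
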